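Compound numbers used below are those of the compound list after the steps. Daucane numbering is used throughout: C1 is the quaternary fusion carbon with the angular methyl, C2 and C3 are CH2, C4 is the isopropyl carbinol, C5 the fusion CH, C6 the aroyloxy carbon, C7=C8 the alkene (methyl on C8), C9 the acetoxy carbon and C10 a CH2. β is the face of the C1 methyl and α the face of H5. In the six-membered-ring intermediates the same atom numbers are kept, C8 is absent and C7 is bonded to C9. Names built on the daucane skeleton are descriptive; the SMILES strings define the structures.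

## Analysis of the target

Compound 25 is a daucane sesquiterpenoid diester in which a cyclopentane (C1–C5) is trans-fused to a cycloheptene (C1, C5–C10). Its five stereocentres are 1R,4R,5S,6S,9S: the angular methyl is β and H5 α, the C4 hydroxyl is β (cis to the angular methyl) with the isopropyl group α, and the C6 and C9 oxygens are both α. The two ester oxygens therefore flank the trisubstituted C7=C8 alkene in a cis-1,4 relationship, and H5 and H6 are anti. The sensitive groups are two different allylic esters on one alkene (they can migrate, ionise or hydrolyse), a tertiary alcohol that dehydrates easily, and a free phenol. The synthesis is hard because a trans-fused seven-membered ring must carry a quaternary centre and a fully substituted carbinol on either side of the fusion methine, an alkene oxygenated at both allylic positions with defined configuration, and three oxygens that have to be told apart. The strategy rests on C8, the methyl-bearing alkene carbon between C7 and the oxygenated C9. Without C8, what remains is a trans-fused cyclohexene (C1, C5, C6, C7, C9, C10) with a C7=C9 bond, a ring that is much easier to close than the cycloheptene and that can be enlarged by exactly one carbon while oxygen is delivered to C9.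

## Retrosynthetic reasoning

**C6 ester (25 to 24 to 19 + 23).** The aroyl C–O bond at C6 is cut first. An ester at C6 could act as a neighbouring group on the allyl cation of the key step and would not survive the strong base used for carbene generation, so it must go on last. Diol 19 has only one acylable hydroxyl, since the C4 hydroxyl is tertiary and hindered. The phenol is carried as a silyl ether (24) that can be removed without touching either ester. Acid chloride 23 comes from 20 through 22.

**Silyl ethers and the C8 methyl (19 to 18 to 17).** The C8–CH3 bond is cut at the alkene carbon because the ring enlargement necessarily leaves a bromine there. A methyl cross-coupling turns that by-product of the mechanism into the required substituent, so C8 needs no separate functionalisation.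

**C8 out of the ring (17 to 16).** The C9–O bond is cut and the C7–C9 bond re-formed, so that C8 becomes the apex of a gem-dibromocyclopropane on a cyclohexene. The forward reaction must ionise one bromide, open the shared bond, and let an acetate nucleophile add at C9 (not C7) on the α face. This one step makes the seven-membered ring, the C9 stereocentre and the handle at C8.

**Cyclopropane (16 to 14 + 15).** The C7–C8 and C8–C9 bonds are cut together; C8 comes from 15 as the dihalocarbene. The carbene should add on the α face, away from the axial C1 methyl. The face is not critical, because the opening that follows makes C7 and C9 trigonal and so erases the configuration of the cyclopropane.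

**C7=C9 (14 to 13 to 12).** The ring alkene is cut by metathesis logic into two vinyl termini, an allyl group on C1 and a silyloxyallyl group on C5. These two arms are trans on the cyclopentane, so the trans fusion is fixed before the ring closes. The tertiary hydroxyl is silylated only after ring closure, directly before the carbene step that requires it to be masked.

**C4–isopropyl (12 to 11).** The C4–C(isopropyl) bond is cut back to a cyclopentanone. Addition occurs on the monocyclic ketone, where the neighbouring C5 side chain blocks one face.

**C5–C6 (11 to 10 to 6 + 7).** This is an aldol disconnection between the C5 enolate carbon and 7. The forward step must set C5 relative to C1 (anti to the allyl group) and C6 relative to C5 (anti aldol).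

**C1–CH3 (6 to 4).** The quaternary centre could be cut at either substituent. Catalytic enantioselective conjugate allylation of a β-methyl enone to a quaternary centre is not a dependable transformation. Copper-catalysed enantioselective addition of a methylaluminium reagent to β-substituted cyclopentenones is established. The allyl group is therefore placed on the enone (4) and the methyl is the nucleophile. Trapping the enolate as 6 keeps its regiochemistry on the hindered side.

**Enone (4 to 1 + 2).** Addition of 2 to the vinylogous ester 1 with carbonyl transposition.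

## Alternatives that were turned down

**Alternative 1:** The disconnection is C1–CH3 together with C5–C6. The forward key step adds methyl (Me3Al, catalytic Cu(OTf)2, chiral NHC) to C1 of enone 4 and traps the aluminium enolate at C5 with an aldehyde to give hydroxy ketone A1; the aldehyde is (2Z)-3-iodobut-2-enal A2.
- For: one step sets C1, C5 and C6 and brings in the C7=C8 alkene with its methyl, its geometry fixed by the reagent. The iodide at C8 is a handle for a later C8–C9 closure. No ring enlargement and no methyl cross-coupling are needed. On convergence and step count it is stronger than the chosen route.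
- Against: A2 is a vinylogous acyl iodide, so a hindered enolate may attack C8 by addition–elimination or isomerise the alkene. The later isopropyl organometallic must tolerate an alkenyl iodide that exchanges readily. The seven-membered ring would then be closed by carbonyl addition from C8 to C9, with nothing controlling the new C9 carbinol.
- Comparison: the same methyl addition opens the chosen route (step 2), so both share that risk. The chosen route asks the enolate only to add to the simplest enal, closes a six-membered ring, and sets C9 under the influence of the angular methyl.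

**Alternative 2:** The disconnection is C4–C5. In the forward key step Rh2(OAc)4 converts diazo ester A3 into a carbene that inserts into the tertiary C4–H bond and closes the cyclopentane A4 with retention at C4.
- For: it makes the most congested bond of the molecule without adding an isopropyl nucleophile to a hindered ketone. C4 is drawn from the chiral pool, and a C–H bond next to silyloxy is activated for insertion. On the C4 problem it is stronger than the chosen route, which relies on an organocerium addition.
- Against: the step closes only the five-membered ring. The quaternary C1 must first be built enantioselectively in an open chain. The acceptor-only carbene can instead attack the acetal oxygens (oxonium ylide) or the methoxy C–H bonds. The C5 configuration is not secured, and the whole cycloheptene with C6, C7=C8 and C9 is still to be built from the ester and acetal groups of A4.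
- Comparison: the chosen route has both rings and four of the five stereocentres in place after eight steps.

**Alternative 3:** The disconnection is C6–C7. In the forward key step CrCl2 with catalytic NiCl2 turns the Z-alkenyl iodide of iodo aldehyde A5 into an alkenylchromium species that adds to the C6 aldehyde (Nozaki–Hiyama–Kishi) and closes the ring to A6.
- For: A6 has the complete skeleton, the alkene, the C8 methyl, the C9 acetate and a free C6 hydroxyl ready for aroylation. The endgame is shorter. C9 is set beforehand by a reagent-controlled step and not by cation capture; on that point it is stronger than the chosen route.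
- Against: A5 needs a long linear synthesis. Its aldehyde is α to C5 and β to a silyloxy carbinol, so it can epimerise or eliminate. The alkenylmetal carries an allylic acetate that can be lost (allene formation or nickel-mediated ionisation). A seven-membered ring is closed directly, and the C6 configuration is left to the addition.
- Comparison: the chosen route sets C6 early in an aldol and closes a six-membered ring by metathesis. The price is a cation capture whose selectivity must come from the substrate.

Key step: step 9

Assumption: the enantiomer of the chiral NHC ligand that delivers methyl to give the 1R quaternary centre in step 2 is selected on test scale; the sense of induction is not derived here.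

Remark on the cyclopropane: in 16 the cyclopropane is placed on the α face, the face left open by the axial angular methyl; this configuration is lost again in step 9.

## Route

Step 1
Reactants: 1 3-ethoxycyclopent-2-en-1-one; 2 allylmagnesium bromide
Product: 4 3-(prop-2-en-1-yl)cyclopent-2-en-1-one, via tertiary allylic alcohol 3 (not isolated)
Conditions: allylMgBr, THF, 0 °C; then 1 M HCl, 0 °C, short contact
Reagents that add atoms: water, O
Why: Stork–Danheiser sequence: 1,2-addition to the vinylogous ester, then acid-promoted ionisation and hydrolysis of the enol ether transposes the carbonyl. Brief cold acid should keep the skipped alkene from moving into conjugation.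

Step 2
Reactants: 4 3-(prop-2-en-1-yl)cyclopent-2-en-1-one
Product: 6 trimethyl{[(3R)-3-methyl-3-(prop-2-en-1-yl)cyclopent-1-en-1-yl]oxy}silane, via dimethylaluminium enolate 5 (not isolated)
Conditions: Me3Al, Cu(OTf)2 (5 mol%), chiral sulfonate-bearing imidazolinium salt (NHC precursor, 5 mol%), THF, −78 to −30 °C; then Me3SiOTf, −78 to 0 °C
Reagents that add atoms: trimethylaluminium, C[Al](C)C; trimethylsilyl trifluoromethanesulfonate, C[Si](C)(C)OS(=O)(=O)C(F)(F)F
Why: Copper-catalysed enantioselective conjugate addition of a methylaluminium reagent to a β-substituted cyclopentenone, a known way to β-quaternary cyclopentanones; the ligand sets C1 (R). Silylation of the aluminium enolate fixes the enolate on the hindered side (C4=C5).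

Step 3
Reactants: 6 trimethyl{[(3R)-3-methyl-3-(prop-2-en-1-yl)cyclopent-1-en-1-yl]oxy}silane; 7 acrolein
Product: 10 (2S,3R)-2-[(1S)-1-hydroxyprop-2-en-1-yl]-3-methyl-3-(prop-2-en-1-yl)cyclopentan-1-one, via lithium enolate 8 (not isolated), via chlorozinc enolate 9 (not isolated)
Conditions: MeLi, THF, 0 °C; ZnCl2, −78 °C; acrolein, −78 °C, 10 min; AcOH quench
Reagents that add atoms: none
Why: MeLi cleaves the silyl enol ether to the regiodefined enolate, and the zinc enolate adds 1,2 to the enal through a closed Zimmerman–Traxler chair (aldol addition). The cyclic E-enolate should give the anti aldol (6S), and the aldehyde should approach C5 anti to the larger allyl group on C1, which puts C6 trans to C10 as the trans fusion requires. Minor diastereomers are removed by chromatography.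

Step 4
Reactants: 10 (2S,3R)-2-[(1S)-1-hydroxyprop-2-en-1-yl]-3-methyl-3-(prop-2-en-1-yl)cyclopentan-1-one
Product: 11 (2S,3R)-2-[(1S)-1-{[tert-butyl(dimethyl)silyl]oxy}prop-2-en-1-yl]-3-methyl-3-(prop-2-en-1-yl)cyclopentan-1-one
Conditions: TBSOTf, 2,6-lutidine, CH2Cl2, −78 °C
Reagents that add atoms: tert-butyldimethylsilyl trifluoromethanesulfonate, CC(C)(C)[Si](C)(C)OS(=O)(=O)C(F)(F)F
Why: Silylation with the triflate at low temperature should outrun retro-aldol cleavage and β-elimination of the β-hydroxy ketone.

Step 5
Reactants: 11 (2S,3R)-2-[(1S)-1-{[tert-butyl(dimethyl)silyl]oxy}prop-2-en-1-yl]-3-methyl-3-(prop-2-en-1-yl)cyclopentan-1-one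
Product: 12 (1R,2S,3R)-2-[(1S)-1-{[tert-butyl(dimethyl)silyl]oxy}prop-2-en-1-yl]-3-methyl-1-(propan-2-yl)-3-(prop-2-en-1-yl)cyclopentan-1-ol
Conditions: iPrMgCl, anhydrous CeCl3, THF, −78 to 0 °C; then cold 0.5 M HCl
Reagents that add atoms: isopropylmagnesium chloride, CC(C)[Mg]Cl
Why: Organocerium addition suppresses enolisation and β-hydride reduction of the hindered ketone. The nucleophile should attack the carbonyl face opposite the adjacent C5 side chain and the C1 methyl, so the hydroxyl ends cis to that side chain (4R).

Step 6
Reactants: 12 (1R,2S,3R)-2-[(1S)-1-{[tert-butyl(dimethyl)silyl]oxy}prop-2-en-1-yl]-3-methyl-1-(propan-2-yl)-3-(prop-2-en-1-yl)cyclopentan-1-ol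
Product: 13 6α-(tert-butyldimethylsilyloxy)-8-nordauc-7(9)-en-4β-ol (trans-fused hexahydroindene; 1R,4R,5S,6S)
Conditions: second-generation Grubbs catalyst (5 mol%), CH2Cl2 (5 mM), 40 °C
Reagents that add atoms: none
Why: Ring-closing metathesis of two monosubstituted alkenes to a cyclohexene. The two arms are trans on the cyclopentane, so closure gives the trans-fused hydrindene.

Step 7
Reactants: 13 6α-(tert-butyldimethylsilyloxy)-8-nordauc-7(9)-en-4β-ol
Product: 14 6α-(tert-butyldimethylsilyloxy)-4β-(triethylsilyloxy)-8-nordauc-7(9)-ene
Conditions: Et3SiOTf, 2,6-lutidine, CH2Cl2, 0 °C to rt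
Reagents that add atoms: triethylsilyl trifluoromethanesulfonate, CC[Si](CC)(CC)OS(=O)(=O)C(F)(F)F
Why: The silyl triflate is reactive enough for a hindered tertiary alcohol. The ether keeps the hydroxyl out of alkoxide–carbene chemistry in the next step.

Step 8
Reactants: 14 6α-(tert-butyldimethylsilyloxy)-4β-(triethylsilyloxy)-8-nordauc-7(9)-ene; 15 bromoform
Product: 16 8,8-dibromo-7α,9α-cyclopropane adduct of 14 (C8 bridges C7 and C9 on the α face; H7 and H9 β)
Conditions: CHBr3, KOtBu, pentane, 0 °C to rt
Reagents that add atoms: none
Why: Dibromocarbene from bromoform and KOtBu adds stereospecifically cis to the ring alkene (cheletropic [2+1] cycloaddition). Attack should occur on the α face, because the axial C1 methyl stands 1,3 to C9 over the β face of the half-chair cyclohexene. The face of addition is not critical, since C7 and C9 become trigonal in step 9.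

Step 9
Reactants: 16 8,8-dibromo-7α,9α-cyclopropane adduct of 14
Product: 17 9α-acetoxy-8-bromo-6α-(tert-butyldimethylsilyloxy)-4β-(triethylsilyloxy)-8-desmethyldauc-7-ene
Conditions: AgOAc (3 equiv), NaOAc, AcOH, 70–80 °C, dark
Reagents that add atoms: silver acetate, CC(=O)[O-].[Ag+]
Why: Ag+ pulls off the endo bromide (the one lying back over the six-membered ring) while the C7–C9 bond opens in a disrotatory sense with the ring carbons turning inward, giving a cis 2-bromoallyl cation (C7–C8–C9) inside a seven-membered ring. The closest known reaction type is the silver-assisted solvolytic ring expansion of 7,7-dibromobicyclo[4.1.0]heptanes to 2-bromocyclohept-2-enyl esters. The cycloheptene arises by one-carbon enlargement of the cyclohexene through cleavage of the shared bond, not by an exo or endo cyclisation. Because C7 and C9 become trigonal in the cation, the configuration of the cyclopropane is erased and only the positions it bridges matter. The step needs regioselectivity for C9 over C7: the inductively withdrawing, non-participating silyloxy group on C6 destabilises charge at C7, and the branched C6 also hinders that terminus. The new stereocentre C9 is set by the substrate: acetate should add on the α face, anti to the axial C1 methyl, which is 1,3 to C9 and blocks the β face. Only the endo bromide can leave, because loss of the exo bromide would demand a trans double bond in the ring; the remaining bromine stays on C8. NaOAc buffers the medium so that the two silyl ethers and the trans fusion, which is not involved, are preserved.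

Step 10
Reactants: 17 9α-acetoxy-8-bromo-6α-(tert-butyldimethylsilyloxy)-4β-(triethylsilyloxy)-8-desmethyldauc-7-ene
Product: 18 9α-acetoxy-6α-(tert-butyldimethylsilyloxy)-4β-(triethylsilyloxy)dauc-7-ene
Conditions: Me2Zn, Pd(dppf)Cl2 (5 mol%), 1,4-dioxane, 70 °C
Reagents that add atoms: dimethylzinc, C[Zn]C
Why: Negishi coupling: zerovalent palladium inserts into the alkenyl C–Br bond, methyl is transferred from zinc, and reductive elimination gives the methyl alkene. Me2Zn leaves esters and silyl ethers alone. Ionisation of the allylic acetate is disfavoured because palladium would have to approach C9 on the methyl-shielded β face.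

Step 11
Reactants: 18 9α-acetoxy-6α-(tert-butyldimethylsilyloxy)-4β-(triethylsilyloxy)dauc-7-ene
Product: 19 9α-acetoxydauc-7-ene-4β,6α-diol
Conditions: HF·pyridine, pyridine, THF, 0 °C to rt
Reagents that add atoms: none
Why: Fluoride cleavage of both silyl ethers under buffered, non-basic conditions, which should avoid acetate migration or hydrolysis.

Step 12
Reactants: 20 4-hydroxybenzoic acid
Product: 22 4-{[tert-butyl(dimethyl)silyl]oxy}benzoic acid, via bis-silylated acid 21 (not isolated)
Conditions: TBSCl (2.3 equiv), imidazole, DMF, rt; then AcOH–THF–H2O, rt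
Reagents that add atoms: tert-butyldimethylsilyl chloride, CC(C)(C)[Si](C)(C)Cl
Why: Bis-silylation followed by selective hydrolysis of the much more labile silyl ester; the aryl silyl ether tolerates dilute acid.

Step 13
Reactants: 22 4-{[tert-butyl(dimethyl)silyl]oxy}benzoic acid
Product: 23 4-{[tert-butyl(dimethyl)silyl]oxy}benzoyl chloride
Conditions: (COCl)2, DMF (cat.), CH2Cl2, 0 °C to rt; evaporate, use crude
Reagents that add atoms: oxalyl chloride, ClC(=O)C(Cl)=O
Why: Standard acid chloride formation through the chloroiminium intermediate; aryl silyl ethers survive these anhydrous conditions.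

Step 14
Reactants: 19 9α-acetoxydauc-7-ene-4β,6α-diol; 23 4-{[tert-butyl(dimethyl)silyl]oxy}benzoyl chloride
Product: 24 9α-acetoxy-4β-hydroxydauc-7-en-6α-yl 4-{[tert-butyl(dimethyl)silyl]oxy}benzoate
Conditions: Et3N, DMAP, CH2Cl2, 0 °C to rt
Reagents that add atoms: none
Why: DMAP-catalysed acylation should select the secondary allylic C6 hydroxyl over the very hindered tertiary C4 hydroxyl; no stereocentre is touched.

Step 15
Reactants: 24 9α-acetoxy-4β-hydroxydauc-7-en-6α-yl 4-{[tert-butyl(dimethyl)silyl]oxy}benzoate
Product: 25 (3R,3aS,4S,7S,8aR)-7-(acetyloxy)-3-hydroxy-6,8a-dimethyl-3-(propan-2-yl)-1,2,3,3a,4,7,8,8a-octahydroazulen-4-yl 4-hydroxybenzoate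
Conditions: KHF2, MeOH, rt
Reagents that add atoms: none
Why: Bifluoride cleaves aryl silyl ethers under conditions that should leave both alkyl esters and the tertiary alcohol untouched.

## Compound list

1 | 3-ethoxycyclopent-2-en-1-one | CCOC1=CC(=O)CC1 | starting material
2 | allylmagnesium bromide | C=CC[Mg]Br | starting material
3 | 3-ethoxy-1-(prop-2-en-1-yl)cyclopent-2-en-1-ol (racemic, formed as its magnesium alkoxide) | C=CCC1(O)C=C(OCC)CC1 | intermediate (not isolated)
4 | 3-(prop-2-en-1-yl)cyclopent-2-en-1-one | C=CCC1=CC(=O)CC1 | intermediate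
5 | dimethylaluminium (3R)-3-methyl-3-(prop-2-en-1-yl)cyclopent-1-en-1-olate | C=CC[C@@]1(C)CCC(O[Al](C)C)=C1 | intermediate (not isolated)
6 | trimethyl{[(3R)-3-methyl-3-(prop-2-en-1-yl)cyclopent-1-en-1-yl]oxy}silane | C=CC[C@@]1(C)CCC(O[Si](C)(C)C)=C1 | intermediate
7 | acrolein (prop-2-enal) | C=CC=O | starting material
8 | lithium (3R)-3-methyl-3-(prop-2-en-1-yl)cyclopent-1-en-1-olate | C=CC[C@@]1(C)CCC(O[Li])=C1 | intermediate (not isolated)
9 | chlorozinc (3R)-3-methyl-3-(prop-2-en-1-yl)cyclopent-1-en-1-olate | C=CC[C@@]1(C)CCC(O[Zn]Cl)=C1 | intermediate (not isolated)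
10 | (2S,3R)-2-[(1S)-1-hydroxyprop-2-en-1-yl]-3-methyl-3-(prop-2-en-1-yl)cyclopentan-1-one | C=CC[C@@]1(C)CCC(=O)[C@@H]1[C@@H](O)C=C | intermediate
11 | (2S,3R)-2-[(1S)-1-{[tert-butyl(dimethyl)silyl]oxy}prop-2-en-1-yl]-3-methyl-3-(prop-2-en-1-yl)cyclopentan-1-one | C=CC[C@@]1(C)CCC(=O)[C@@H]1[C@@H](O[Si](C)(C)C(C)(C)C)C=C | intermediate
12 | (1R,2S,3R)-2-[(1S)-1-{[tert-butyl(dimethyl)silyl]oxy}prop-2-en-1-yl]-3-methyl-1-(propan-2-yl)-3-(prop-2-en-1-yl)cyclopentan-1-ol | C=CC[C@@]1(C)CC[C@@](O)(C(C)C)[C@@H]1[C@@H](O[Si](C)(C)C(C)(C)C)C=C | intermediate
13 | 6α-(tert-butyldimethylsilyloxy)-8-nordauc-7(9)-en-4β-ol (trans-fused hexahydroindene) | C[C@]12CC[C@@](O)(C(C)C)[C@@H]1[C@@H](O[Si](C)(C)C(C)(C)C)C=CC2 | intermediate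
14 | 6α-(tert-butyldimethylsilyloxy)-4β-(triethylsilyloxy)-8-nordauc-7(9)-ene | C[C@]12CC[C@@](O[Si](CC)(CC)CC)(C(C)C)[C@@H]1[C@@H](O[Si](C)(C)C(C)(C)C)C=CC2 | intermediate
15 | bromoform | BrC(Br)Br | starting material
16 | 8,8-dibromo-7α,9α-cyclopropane adduct of 14 (α-fused; H7 and H9 β) | BrC1(Br)[C@H]2C[C@@]3(C)CC[C@@](O[Si](CC)(CC)CC)(C(C)C)[C@@H]3[C@@H](O[Si](C)(C)C(C)(C)C)[C@@H]12 | intermediate
17 | 9α-acetoxy-8-bromo-6α-(tert-butyldimethylsilyloxy)-4β-(triethylsilyloxy)-8-desmethyldauc-7-ene | CC(=O)O[C@H]1C[C@@]2(C)CC[C@@](O[Si](CC)(CC)CC)(C(C)C)[C@@H]2[C@@H](O[Si](C)(C)C(C)(C)C)C=C1Br | intermediate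
18 | 9α-acetoxy-6α-(tert-butyldimethylsilyloxy)-4β-(triethylsilyloxy)dauc-7-ene | CC(=O)O[C@H]1C[C@@]2(C)CC[C@@](O[Si](CC)(CC)CC)(C(C)C)[C@@H]2[C@@H](O[Si](C)(C)C(C)(C)C)C=C1C | intermediate
19 | 9α-acetoxydauc-7-ene-4β,6α-diol | CC(=O)O[C@H]1C[C@@]2(C)CC[C@@](O)(C(C)C)[C@@H]2[C@@H](O)C=C1C | intermediate
20 | 4-hydroxybenzoic acid | OC(=O)c1ccc(O)cc1 | starting material
21 | tert-butyldimethylsilyl 4-{[tert-butyl(dimethyl)silyl]oxy}benzoate | CC(C)(C)[Si](C)(C)OC(=O)c1ccc(O[Si](C)(C)C(C)(C)C)cc1 | intermediate (not isolated)
22 | 4-{[tert-butyl(dimethyl)silyl]oxy}benzoic acid | CC(C)(C)[Si](C)(C)Oc1ccc(cc1)C(O)=O | intermediate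
23 | 4-{[tert-butyl(dimethyl)silyl]oxy}benzoyl chloride | CC(C)(C)[Si](C)(C)Oc1ccc(cc1)C(Cl)=O | intermediate
24 | 9α-acetoxy-4β-hydroxydauc-7-en-6α-yl 4-{[tert-butyl(dimethyl)silyl]oxy}benzoate | CC(=O)O[C@H]1C[C@@]2(C)CC[C@@](O)(C(C)C)[C@@H]2[C@@H](OC(=O)c2ccc(O[Si](C)(C)C(C)(C)C)cc2)C=C1C | intermediate
25 | (3R,3aS,4S,7S,8aR)-7-(acetyloxy)-3-hydroxy-6,8a-dimethyl-3-(propan-2-yl)-1,2,3,3a,4,7,8,8a-octahydroazulen-4-yl 4-hydroxybenzoate | CC(=O)O[C@H]1C[C@@]2(C)CC[C@@](O)(C(C)C)[C@@H]2[C@@H](OC(=O)c2ccc(O)cc2)C=C1C | target

## Step count and least certain steps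

Total: 15 steps. Longest linear sequence: 13 steps (steps 1–11, 14, 15); steps 12 and 13 are a two-step side branch.

**Step 9 (key step).** The most likely failure is poor facial selectivity of acetate capture at C9: the bias comes only from the C1 methyl two atoms away, and ion pairing with the departing silver bromide could erode it. Capture at the C7 terminus and partial loss of the silyl ethers in warm acetic acid are further risks. Fallback, from 16 back to 17: the opening is run hydrolytically at room temperature (AgBF4, CaCO3, aqueous acetone) to the C9-epimeric 8-bromo allylic alcohols F1. Dess–Martin oxidation gives the α-bromo enone F2. Corey–Bakshi–Shibata reduction with the (R)-2-methyl-oxazaborolidine and catecholborane, in which the bromoalkenyl carbon is the large group, should give the 9α (9S) alcohol F3 under reagent control. Acetylation (Ac2O, pyridine, DMAP) gives 17.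

**Step 3.** Two selectivities are uncertain. Facial discrimination at C5 rests on methyl against allyl at the neighbouring quaternary centre and may be modest. Simple diastereoselection of a cyclic enolate with a small enal may also be poor, so that much of the material appears with the wrong C6 configuration. Material with C6 cis to the allyl group would end in the cis-fused series and is removed by chromatography at 10 or 13; that loss is not repaired. The C6-epimeric material is recovered by the fallback, from 6 back to 13. Step 3 is run as described and the syn aldol, (2S,3R)-2-[(1R)-1-hydroxyprop-2-en-1-yl]-3-methyl-3-(prop-2-en-1-yl)cyclopentan-1-one F4, is collected. Silylation under the conditions of step 4 gives its silyl ether F5, isopropylcerium addition as in step 5 gives the carbinol F6, and metathesis as in step 6 gives the 6β-silyloxy hydrindenol F7. Fluoride (Bu4NF, THF) frees the 4β,6β-diol F8. Mitsunobu reaction of its pseudoaxial allylic hydroxyl (4-nitrobenzoic acid, PPh3, diisopropyl azodicarboxylate) gives with inversion the 6α 4-nitrobenzoate F9. Methanolysis (K2CO3, MeOH) gives the 4β,6α-diol F10, and selective silylation of the secondary hydroxyl (TBSOTf, 1 equiv, 2,6-lutidine, −78 °C) gives 13.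

**Step 2.** Enantioselectivity for methyl addition to five-membered enones is substrate-dependent, and the skipped alkene may isomerise under the Lewis acidic conditions. Fallback, from 4 back to 10: achiral copper catalysis (CuBr·SMe2, Me3Al, then Me3SiOTf) gives the racemic silyl enol ether F11, and the aldol of step 3 gives the racemic anti aldol F12. Lipase-mediated acylation (Candida antarctica lipase B, vinyl acetate) should, by the usual enantiopreference for secondary carbinols with one medium and one large group, acylate the (1R)-carbinol enantiomer to its acetate F13 and leave 10.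

**Step 10.** Zerovalent palladium may ionise the allylic acetate in competition with slow insertion into a hindered alkenyl bromide, which would lead to loss or scrambling of the C9 oxygen. Fallback, from 17 back to 18: methanolysis (K2CO3, MeOH) gives bromo alcohol F3. Suzuki–Miyaura methylation on the free alcohol (trimethylboroxine, Pd(PPh3)4, K2CO3, dioxane–water, 90 °C) gives the 8-methyl 9α-alcohol F14, and acetylation (Ac2O, pyridine, DMAP) gives 18.

## Further compounds

F1 | step 9 | 8-bromo-6α-(tert-butyldimethylsilyloxy)-4β-(triethylsilyloxy)-8-desmethyldauc-7-en-9-ol (C9 epimers) | OC1C[C@@]2(C)CC[C@@](O[Si](CC)(CC)CC)(C(C)C)[C@@H]2[C@@H](O[Si](C)(C)C(C)(C)C)C=C1Br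
F2 | step 9 | 8-bromo-6α-(tert-butyldimethylsilyloxy)-4β-(triethylsilyloxy)-8-desmethyldauc-7-en-9-one | O=C1C[C@@]2(C)CC[C@@](O[Si](CC)(CC)CC)(C(C)C)[C@@H]2[C@@H](O[Si](C)(C)C(C)(C)C)C=C1Br
F3 | step 9 | 8-bromo-6α-(tert-butyldimethylsilyloxy)-4β-(triethylsilyloxy)-8-desmethyldauc-7-en-9α-ol | O[C@H]1C[C@@]2(C)CC[C@@](O[Si](CC)(CC)CC)(C(C)C)[C@@H]2[C@@H](O[Si](C)(C)C(C)(C)C)C=C1Br
F4 | step 3 | (2S,3R)-2-[(1R)-1-hydroxyprop-2-en-1-yl]-3-methyl-3-(prop-2-en-1-yl)cyclopentan-1-one (C6 epimer of 10) | C=CC[C@@]1(C)CCC(=O)[C@@H]1[C@H](O)C=C
F5 | step 3 | (2S,3R)-2-[(1R)-1-{[tert-butyl(dimethyl)silyl]oxy}prop-2-en-1-yl]-3-methyl-3-(prop-2-en-1-yl)cyclopentan-1-one (C6 epimer of 11) | C=CC[C@@]1(C)CCC(=O)[C@@H]1[C@H](O[Si](C)(C)C(C)(C)C)C=C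
F6 | step 3 | (1R,2S,3R)-2-[(1R)-1-{[tert-butyl(dimethyl)silyl]oxy}prop-2-en-1-yl]-3-methyl-1-(propan-2-yl)-3-(prop-2-en-1-yl)cyclopentan-1-ol (C6 epimer of 12) | C=CC[C@@]1(C)CC[C@@](O)(C(C)C)[C@@H]1[C@H](O[Si](C)(C)C(C)(C)C)C=C
F7 | step 3 | 6β-(tert-butyldimethylsilyloxy)-8-nordauc-7(9)-en-4β-ol (C6 epimer of 13) | C[C@]12CC[C@@](O)(C(C)C)[C@@H]1[C@H](O[Si](C)(C)C(C)(C)C)C=CC2
F8 | step 3 | 8-nordauc-7(9)-ene-4β,6β-diol | C[C@]12CC[C@@](O)(C(C)C)[C@@H]1[C@H](O)C=CC2
F9 | step 3 | 4β-hydroxy-8-nordauc-7(9)-en-6α-yl 4-nitrobenzoate | C[C@]12CC[C@@](O)(C(C)C)[C@@H]1[C@@H](OC(=O)c3ccc(cc3)[N+](=O)[O-])C=CC2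
F10 | step 3 | 8-nordauc-7(9)-ene-4β,6α-diol | C[C@]12CC[C@@](O)(C(C)C)[C@@H]1[C@@H](O)C=CC2
F11 | step 2 | racemic trimethyl{[3-methyl-3-(prop-2-en-1-yl)cyclopent-1-en-1-yl]oxy}silane | C=CCC1(C)CCC(O[Si](C)(C)C)=C1
F12 | step 2 | racemic anti aldol (10 and its enantiomer, relative configuration as in 10) | C=CCC1(C)CCC(=O)C1C(O)C=C
F13 | step 2 | (1R)-1-[(1R,2S)-2-methyl-5-oxo-2-(prop-2-en-1-yl)cyclopentyl]prop-2-en-1-yl acetate (acetate of the enantiomer of 10) | C=CC[C@]1(C)CCC(=O)[C@H]1[C@H](OC(C)=O)C=C
F14 | step 10 | 6α-(tert-butyldimethylsilyloxy)-4β-(triethylsilyloxy)dauc-7-en-9α-ol | O[C@H]1C[C@@]2(C)CC[C@@](O[Si](CC)(CC)CC)(C(C)C)[C@@H]2[C@@H](O[Si](C)(C)C(C)(C)C)C=C1C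
A1 | alternative 1 | 3-allyl-2-[(1R,2Z)-1-hydroxy-3-iodobut-2-en-1-yl]-3-methylcyclopentan-1-one (2S,3R) | C=CC[C@@]1(C)CCC(=O)[C@@H]1[C@@H](O)/C=C(/C)I
A2 | alternative 1 | (2Z)-3-iodobut-2-enal | C/C(I)=C/C=O
A3 | alternative 2 | methyl 2-diazo-3-(2,2-dimethoxyethyl)-3,7-dimethyl-6-{[tert-butyl(dimethyl)silyl]oxy}octanoate | COC(=O)C(=[N+]=[N-])[C@@](C)(CC(OC)OC)CC[C@@H](O[Si](C)(C)C(C)(C)C)C(C)C
A4 | alternative 2 | methyl 2-{[tert-butyl(dimethyl)silyl]oxy}-5-(2,2-dimethoxyethyl)-5-methyl-2-(propan-2-yl)cyclopentane-1-carboxylate | COC(=O)[C@@H]1[C@@](C)(CC(OC)OC)CC[C@@]1(O[Si](C)(C)C(C)(C)C)C(C)C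
A5 | alternative 3 | (3Z)-1-[2-formyl-1-methyl-3-(propan-2-yl)-3-(triethylsilyloxy)cyclopentyl]-4-iodo-3-methylbut-3-en-2-yl acetate | CC(=O)O[C@@H](C[C@@]1(C)CC[C@@](O[Si](CC)(CC)CC)(C(C)C)[C@@H]1C=O)/C(C)=C\I
A6 | alternative 3 | 9α-acetoxy-4β-(triethylsilyloxy)dauc-7-en-6α-ol | CC(=O)O[C@H]1C[C@@]2(C)CC[C@@](O[Si](CC)(CC)CC)(C(C)C)[C@@H]2[C@@H](O)C=C1C
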